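Numbering used throughout: the side chain runs from C1' (the carbinol carbon on C4 of the central oxazole) to C6' (the methyl group). Compound numbers are those of the steps and of the compound list.

## The problem

Compound 24 is an open six-carbon chain attached through C1' to C4 of a 2,4-disubstituted oxazole; C2 of that ring carries a CH2 group that ends at C5 of a second oxazole with free C2–H and C4–H. No ring other than the two heteroaromatic ones is present, so the work lies in building the chain and in four stereocentres: C1' (R, acylated by 13-methyltetradecanoic acid), C3' (S), C4' (R) and C5' (S), related 1',3'-syn, 3',4'-anti and 4',5'-syn. The C4'/C5' pair has no neighbour to lean on and must be set absolutely; once it exists, the C4' oxygen can steer addition to a C3' aldehyde (Felkin–Anh, anti), and the C5' oxygen supports the same face in an open transition state. C1' lies 1,3 to C3' and could be set from it, but only the C1' oxygen is to be acylated, so the two oxygens must be told apart and a reagent-controlled reduction of a C1' ketone is the cleaner answer. The C1' ester is heterobenzylic and sits 1,3 to a hydroxyl, so base (acyl shift, methanolysis) and hydrogenolysis are unwelcome at the end. The terminal oxazole C2–H and the CH2 between the rings are acidic, and both ring nitrogens bind Lewis acids. The enabling feature: with C3' written as an ester carbon and C5' as a ketone, C4' is the α-carbon of a 2-alkoxy-3-oxobutanoate and epimerises freely, so one reduction of the C5' carbonyl can fix C4' and C5' together from a racemate.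

## Retrosynthesis

**24 to 23 (three O–Si bonds).** The last step should only uncover the hydroxyls at C3', C4' and C5'. Silyl ethers are preferred over benzyl ethers (hydrogenolysis beside a heterobenzylic ester) and over an acetonide (warm aqueous acid), because fluoride in a pyridine-buffered medium leaves the C1' ester in place. Compound 23 is no simpler in skeleton, but it has no free hydroxyl, which the preceding acylation needs. The forward step must remove three secondary silyl ethers, two of them vicinal, without acyl shift.

**23 to 21 and 22, then 21 to 20 (C1'–O acyl bond, then C1'–H).** The acyl bond is cut to alcohol 21 and acid 22, and the C1'–H bond to ketone 20. A hydroxyl-directed 1,3-syn reduction of the unprotected aldol 19 would set C1' equally well, but it would leave a 1',3'-diol whose two secondary hydroxyls cannot be distinguished in the acylation. With C3' silylated first, the acyl group has one place to go. The price is that the reducing agent, not the substrate, must supply the facial selectivity, treating the oxazolyl group as the large and the CH2 group as the small substituent of an aryl alkyl ketone.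

**20 to 19 to 6 and 18 (C2'–C3' bond).** This is the fragment union of the bis-oxazole unit and a four-carbon aldehyde.
- Cutting C1'–C2' instead (an oxazole-4-carbaldehyde plus a methyl ketone from the polyol end) would create the new centre at C1', 1,4 and 1,5 from the existing ones, and would give a β-oxygenated ketone prone to elimination once acylated.
- The C2'–C3' cut puts the new centre next to C4', and the forward reaction must deliver 3',4'-anti.
- For a syn-2,3-bis(silyloxy) aldehyde such as 6, enolates reacting through closed transition states (boron, lithium) are expected to be poorly selective, because the Cornforth-type arrangement leading to anti is destabilised by the C5' substituent.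
- In an open, Lewis acid-promoted transition state, the polar Felkin–Anh preference of the C4' oxygen and the 1,3-anti preference of the C5' oxygen favour the same face.
- The union is therefore planned as a Mukaiyama aldol of enol silane 18, not as a boron aldol of ketone 17.

**18 to 17 to 16 to 15 (O–Si, then C1'–C2', then the amide C–N).** The enol silane comes from methyl ketone 17 by soft enolisation. The C1'–C2' bond is cut to Weinreb amide 16, and that to methyl ester 15. Going through the amide costs one step over direct addition to the ester, but guarantees a single methyl addition. Ester 15 is simpler in that it has no enolisable ketone during the preceding ring synthesis. The organometallic step must be faster than metalation of the oxazole C2–H and of the bridging CH2.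

**15 to 12 and 13 (C4–C5 and O1–C2 of the terminal oxazole).** The terminal ring is cut to aldehyde 14, carried as its diethyl acetal 12, and TosMIC 13. Making this ring early on a small ester is preferred over making it last, because the basic methanol medium would not tolerate the C1' ester and because 14 is an enolisable heteroarylacetaldehyde best tried where material is cheap. The precursor 12 is a mono-oxazole with a masked aldehyde. The forward reaction needs isocyanide addition to outpace self-condensation of 14.

**12 to 10 to 7 and 8 (O1–C5 and the C4=C5 unsaturation of the central oxazole, then the amide bond).** The central ring is cut by the serine logic: C4, C5, N3 and C1' come from serine ester 8, and C2 with its side arm from the acyl part. Oxazoline 11 is the intermediate between amide 10 and oxazole 12. The acyl part is taken from ester 7 by way of carboxylate 9, so that the acid-sensitive β,β-dialkoxy acid is never set free. Both starting materials are commodity chemicals.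

**6 to 5 to 4 to 3 (C3' oxidation level and protecting groups).** Aldehyde 6 comes from ester 5 by partial reduction, 5 from diol 4 by double silylation, and 4 from benzyl ether 3 by hydrogenolysis. The benzyl group is kept only as long as it is needed as the α-alkoxy substituent of the key step. Removing it on the four-carbon ester means that no benzyl ether has to be cleaved later beside the oxazoles and the C1' ester.

**3 to 2 to 1 (C5'–H, then C4'–C5').** Hydroxy ester 3 is cut at the C3–H bond (C5'–H of the target) to racemic keto ester 2, and 2 at its C2–C3 bond (C4'–C5') to ester 1 by a Claisen acetylation. This is preferred over dihydroxylating an alkene or drawing on an amino acid because it turns a racemate, one step from an achiral ester, into the syn diad by a reduction that uses the lability of C4' rather than fighting it. The forward reduction must give syn over anti and one enantiomer over the other at once.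

## Roads not taken

Alternative 1: The terminal oxazole is cut last at C4–C5 and O1–C2. In the forward sense TosMIC 13 would add to the (oxazol-2-yl)acetaldehyde A2 under K2CO3 in methanol to give the protected bis-oxazole A1.
- Merits: the aldol and the C1' reduction would be run on a mono-oxazole with no acidic C2–H, no doubly activated methylene and only one Lewis basic nitrogen. The bis-oxazole would meet no organometallic reagent and no Lewis acid.
- Weak points: A2 is the same kind of enolisable heteroarylacetaldehyde as 14, but at the most advanced stage. The basic methanol medium forbids the C1' ester, so A1 carries a PMB ether there. After ring formation, PMB removal, acylation and deprotection (including acetonide hydrolysis beside the ester) still follow, with three kinds of protecting group to manage.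
- Comparison: both plans use the same ring-forming reaction. The chosen plan runs it in step 8, where failure costs three steps of cheap material, and pays by carrying the bis-oxazole through steps 9 to 12. In that respect Alternative 1 is the better plan. It is silent on the origin of C4'/C5', which the chosen plan answers.

Alternative 2: The C1'–C4(oxazole) bond is cut. The stannylated glycal A4, tributyl(3,4-O-isopropylidene-L-fucal-1-yl)stannane, would be coupled with the oxazol-4-yl triflate A5 under Pd(PPh3)4 and CuI to give the C-aryl glycal A3.
- Merits: C3', C4' and C5' come from a 6-deoxy-L-galactose skeleton with the correct configurations and are already differentiated (acetonide on O3' and O4', ring oxygen on C5'). Hydrolysis of the enol ether of A3 gives the C1' ketone and the free C5' hydroxyl.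
- Weak points: A5 is the triflate of a 4-hydroxyoxazole, whose parent prefers the oxazol-4(5H)-one form and is hard to sulfonylate cleanly, and it needs its own sequence. Making A4 requires tert-butyllithium. Organotin waste is unavoidable. After hydration the C5' hydroxyl must be protected and the C1' ketone still needs a reagent-controlled reduction, so C1' is solved no better. The sugar belongs to the costly enantiomeric series.
- Comparison: Alternative 2 is clearly superior in stereochemical economy for C3' to C5', since three centres are bought and none made. The chosen plan needs the dynamic kinetic reduction and an aldol whose selectivity is a prediction. It sets against this cheap achiral inputs, no tin, no fragile heteroaryl triflate, and reaction types well charted on oxazole substrates.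

Alternative 3: The bond between C2 of the central oxazole and the bridging CH2 is cut. The C2-zincated oxazole A7, carrying the acylated and protected chain, would be coupled with 5-(bromomethyl)oxazole A8 under Pd(PPh3)4 to give A6.
- Merits: this is the most convergent plan. The terminal ring arrives as a small building block, the acidic methylene is created in the last C–C bond-forming step, and A6 is one acidic deprotection from 24.
- Weak points: A7 must be generated by metalation at C2 in the presence of the C1' ester and an acidic heterobenzylic C1'–H. 2-Metalated oxazoles equilibrate with open-chain isocyano enolates until they are on zinc. A8 is a reactive heteroarylmethyl bromide prone to self-quaternisation, with an acidic C2–H of its own. Homocoupling competes in such sp2–sp3 couplings. A failed coupling loses the complete acylated chain.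
- Comparison: in convergence Alternative 3 is better, since the chosen plan builds the bis-oxazole linearly before the union. The chosen plan sets against this a union that creates a stereocentre as it joins the fragments, and no organometallic chemistry in the presence of the ester.

Key step: step 2

Assumption: one enantiomer of the TsDPEN complex is expected to give the 3S carbinol from 2; whichever does so is used, and the route is written for it.

## Route

Step 1
Reactants: 1 ethyl 2-(benzyloxy)acetate
Product: 2 ethyl 2-(benzyloxy)-3-oxobutanoate (racemic)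
Conditions: LiN(SiMe3)2 (2.1 equiv), THF, −78 °C; N-acetylimidazole, −78 to −20 °C; aq. NH4Cl
Reagents that add atoms: N-acetylimidazole, CC(=O)n1ccnc1
Why: Crossed Claisen condensation: the lithium enolate of 1 is C-acylated by the acyl imidazole, and the second equivalent of base turns 2 into its enolate so that it neither quenches unreacted enolate nor is acylated again. The centre formed at C2 is left racemic on purpose, since step 2 consumes both enantiomers.

Step 2
Reactants: 2 ethyl 2-(benzyloxy)-3-oxobutanoate (racemic)
Product: 3 ethyl (2R,3S)-2-(benzyloxy)-3-hydroxybutanoate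
Conditions: RuCl(p-cymene)(TsDPEN) (1 mol %, enantiomer giving 3S), HCO2H/Et3N (5:2), CH2Cl2, 30 °C
Reagents that add atoms: none
Why: Noyori–Ikariya asymmetric transfer hydrogenation run as a dynamic kinetic resolution, the known syn-selective reduction of 2-alkoxy-3-oxo esters. Formate converts the 16-electron ruthenium amide into the Ru–H/N–H species, which passes hydride to the ketone carbon and a proton to its oxygen through a six-membered outer-sphere transition state without the substrate binding to the metal; CO2 is lost and the cycle repeats. C2–H of 2 lies between ketone and ester and is exchanged through the enol in the triethylammonium formate medium, so the two enantiomers of 2 should interconvert faster than either is reduced. The new C3 centre (C5') is set by the diamine ligand, which selects one face of the ketone, the ligand enantiomer being chosen to give 3S. C2 (C4') is fixed by kinetic selection: only the substrate enantiomer that can place its C–OBn bond anti to the incoming hydride on that face (Felkin–Anh arrangement, no chelation because the ruthenium hydride has no free site) reacts fast, which gives the syn 2R,3S isomer. The β-hydroxy ester 3 lacks the doubly activated C2–H and should not epimerise, so the selection is kept. No ring closes and no skeletal bond forms; the step needs syn over anti and one enantiomer over the other at once, and both rest on the fast racemisation secured by the 1,3-dicarbonyl and on the facial bias of the catalyst.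

Step 3
Reactants: 3 ethyl (2R,3S)-2-(benzyloxy)-3-hydroxybutanoate
Product: 4 ethyl (2R,3S)-2,3-dihydroxybutanoate
Conditions: H2 (1 atm), 10% Pd/C, EtOH, rt
Reagents that add atoms: none
Why: Hydrogenolysis of the benzyl ether; neither stereocentre is touched. The benzyl group has served as the α-alkoxy substituent of step 2 and is removed here so that no hydrogenolysis is needed later beside the oxazoles and the C1' ester.

Step 4
Reactants: 4 ethyl (2R,3S)-2,3-dihydroxybutanoate
Product: 5 ethyl (2R,3S)-2,3-bis[(tert-butyldimethylsilyl)oxy]butanoate
Conditions: TBSOTf (2.4 equiv), 2,6-lutidine, CH2Cl2, 0 °C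
Reagents that add atoms: tert-butyldimethylsilyl trifluoromethanesulfonate (TBSOTf), CC(C)(C)[Si](C)(C)OS(=O)(=O)C(F)(F)F
Why: Silyl ether formation at both secondary hydroxyls; the triflate is needed for the second, crowded position, and the hindered pyridine base does not epimerise C2.

Step 5
Reactants: 5 ethyl (2R,3S)-2,3-bis[(tert-butyldimethylsilyl)oxy]butanoate
Product: 6 (2R,3S)-2,3-bis[(tert-butyldimethylsilyl)oxy]butanal
Conditions: iBu2AlH (1.1 equiv), CH2Cl2, −78 °C; MeOH, aq. potassium sodium tartrate
Reagents that add atoms: none
Why: Partial reduction of an ester with iBu2AlH; the α-silyloxy group stabilises the tetrahedral aluminium hemiacetal, which collapses to the aldehyde only on work-up. The aldehyde is used without delay to keep C2 intact.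

Step 6
Reactants: 7 ethyl 3,3-diethoxypropanoate; 8 L-serine methyl ester hydrochloride
Product: 10 methyl N-(3,3-diethoxypropanoyl)-L-serinate, via sodium 3,3-diethoxypropanoate 9 (not isolated)
Conditions: NaOH (1.0 equiv), EtOH/H2O, rt; evaporate; then 8, EDC·HCl, HOBt, DMF, 0 °C to rt
Reagents that add atoms: sodium hydroxide, [Na+].[OH-] (its oxygen becomes one of the two carboxylate oxygens of 9)
Why: Ester saponification followed by carbodiimide/HOBt amide coupling in the same flask, so that the acid-sensitive β,β-dialkoxy acid is never set free. The serine unit is the amine partner and cannot racemise by the oxazolone path.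

Step 7
Reactants: 10 methyl N-(3,3-diethoxypropanoyl)-L-serinate
Product: 12 methyl 2-(2,2-diethoxyethyl)-1,3-oxazole-4-carboxylate, via oxazoline ester 11 (not isolated)
Conditions: DAST (1.1 equiv), CH2Cl2, −78 °C; then BrCCl3, DBU, 0 °C to rt
Reagents that add atoms: none
Why: Cyclodehydration followed by dehydrogenation: DAST activates the serine hydroxyl, the amide oxygen displaces it (5-exo-tet) to give oxazoline 11, and bromination at C4 with loss of HBr aromatises the ring. The acetal is inert to both reagents; if ethanol were lost to give the enol ether, step 8 would hydrolyse it to the same aldehyde.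

Step 8
Reactants: 12 methyl 2-(2,2-diethoxyethyl)-1,3-oxazole-4-carboxylate; 13 tosylmethyl isocyanide (TosMIC)
Product: 15 methyl 2-(1,3-oxazol-5-ylmethyl)-1,3-oxazole-4-carboxylate, via oxazolylacetaldehyde 14 (not isolated)
Conditions: TFA/H2O (9:1), CH2Cl2, 0 °C to rt; evaporate; then 13, K2CO3, MeOH, 65 °C
Reagents that add atoms: water, O
Why: Acetal hydrolysis followed by the van Leusen oxazole synthesis: the TosMIC anion adds to the aldehyde, the alkoxide closes onto the isocyanide carbon (5-endo-dig), and loss of toluenesulfinate gives the 5-substituted oxazole. The methyl ester is indifferent to K2CO3 in methanol.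

Step 9
Reactants: 15 methyl 2-(1,3-oxazol-5-ylmethyl)-1,3-oxazole-4-carboxylate
Product: 16 N-methoxy-N-methyl-2-(1,3-oxazol-5-ylmethyl)-1,3-oxazole-4-carboxamide
Conditions: MeNH(OMe)·HCl, AlMe3, CH2Cl2, 0 °C to rt; aq. potassium sodium tartrate
Reagents that add atoms: N,O-dimethylhydroxylamine hydrochloride, Cl.CNOC
Why: Weinreb amide formation by aluminium amide aminolysis of the methyl ester; the aluminium amide is not basic enough to metalate the oxazole C2–H or the bridging CH2.

Step 10
Reactants: 16 N-methoxy-N-methyl-2-(1,3-oxazol-5-ylmethyl)-1,3-oxazole-4-carboxamide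
Product: 17 1-[2-(1,3-oxazol-5-ylmethyl)-1,3-oxazol-4-yl]ethan-1-one
Conditions: MeMgBr (1.5 equiv), THF, −78 to 0 °C; aq. NH4Cl
Reagents that add atoms: methylmagnesium bromide, C[Mg]Br
Why: Weinreb ketone synthesis: the chelated tetrahedral magnesium adduct holds until work-up, so one methyl group (C2') is added. At low temperature, addition to the amide should be faster than deprotonation of the heteroaryl positions by the methyl Grignard reagent.

Step 11
Reactants: 17 1-[2-(1,3-oxazol-5-ylmethyl)-1,3-oxazol-4-yl]ethan-1-one
Product: 18 5-({4-[1-(trimethylsilyloxy)ethenyl]-1,3-oxazol-2-yl}methyl)-1,3-oxazole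
Conditions: TMSOTf, Et3N, CH2Cl2, 0 °C; pentane, filter
Reagents that add atoms: trimethylsilyl trifluoromethanesulfonate (TMSOTf), C[Si](C)(C)OS(=O)(=O)C(F)(F)F
Why: Soft enolisation to the enol silane: O-silylation of the ketone activates the methyl group for deprotonation by the amine, so the acidic heteroaryl positions are bypassed and only one regioisomer is possible. Compound 18 is used crude after removal of the ammonium salt.

Step 12
Reactants: 6 (2R,3S)-2,3-bis[(tert-butyldimethylsilyl)oxy]butanal; 18 5-({4-[1-(trimethylsilyloxy)ethenyl]-1,3-oxazol-2-yl}methyl)-1,3-oxazole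
Product: 19 (3S,4S,5S)-4,5-bis[(tert-butyldimethylsilyl)oxy]-3-hydroxy-1-[2-(1,3-oxazol-5-ylmethyl)-1,3-oxazol-4-yl]hexan-1-one
Conditions: BF3·OEt2 (3.5 equiv), CH2Cl2, −78 °C; aq. NaHCO3
Reagents that add atoms: none
Why: Mukaiyama aldol addition through an open transition state, forming C2'–C3'. BF3 cannot chelate, so the α-silyloxy group of 6 takes the polar Felkin–Anh position anti to the nucleophile (3,4-anti product), and in this syn aldehyde the 1,3-anti preference of the β-silyloxy group points to the same face; both effects add up to 3S at the new centre. Excess BF3·OEt2 covers what the two oxazole nitrogens bind.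

Step 13
Reactants: 19 (3S,4S,5S)-4,5-bis[(tert-butyldimethylsilyl)oxy]-3-hydroxy-1-[2-(1,3-oxazol-5-ylmethyl)-1,3-oxazol-4-yl]hexan-1-one
Product: 20 (3S,4R,5S)-3,4,5-tris[(tert-butyldimethylsilyl)oxy]-1-[2-(1,3-oxazol-5-ylmethyl)-1,3-oxazol-4-yl]hexan-1-one
Conditions: TBSOTf, 2,6-lutidine, CH2Cl2, −78 to 0 °C
Reagents that add atoms: tert-butyldimethylsilyl trifluoromethanesulfonate (TBSOTf), CC(C)(C)[Si](C)(C)OS(=O)(=O)C(F)(F)F
Why: Silyl ether formation at the C3 hydroxyl under non-basic, cold conditions, which avoids retro-aldol cleavage and β-elimination of the β-hydroxy ketone.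

Step 14
Reactants: 20 (3S,4R,5S)-3,4,5-tris[(tert-butyldimethylsilyl)oxy]-1-[2-(1,3-oxazol-5-ylmethyl)-1,3-oxazol-4-yl]hexan-1-one
Product: 21 (1R,3S,4R,5S)-3,4,5-tris[(tert-butyldimethylsilyl)oxy]-1-[2-(1,3-oxazol-5-ylmethyl)-1,3-oxazol-4-yl]hexan-1-ol
Conditions: (S)-2-methyl-CBS-oxazaborolidine (0.5 equiv), BH3·SMe2, THF, −30 °C; MeOH
Reagents that add atoms: none
Why: Corey–Bakshi–Shibata reduction: the oxazol-4-yl group takes the place of the large (aryl) substituent and the CH2 chain that of the small one, so the (S)-catalyst should deliver hydride to give the 1R carbinol (1,3-syn to C3–O), as acetophenone gives (R)-1-phenylethanol. Catalyst control is used because the β-silyloxy group exerts little bias of its own.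

Step 15
Reactants: 21 (1R,3S,4R,5S)-3,4,5-tris[(tert-butyldimethylsilyl)oxy]-1-[2-(1,3-oxazol-5-ylmethyl)-1,3-oxazol-4-yl]hexan-1-ol; 22 13-methyltetradecanoic acid
Product: 23 (1R,3S,4R,5S)-3,4,5-tris[(tert-butyldimethylsilyl)oxy]-1-[2-(1,3-oxazol-5-ylmethyl)-1,3-oxazol-4-yl]hexyl 13-methyltetradecanoate
Conditions: EDC·HCl, DMAP, CH2Cl2, 0 °C to rt
Reagents that add atoms: none
Why: Steglich esterification of the secondary alcohol; the C1–O bond is not broken, so the configuration at C1 is retained.

Step 16
Reactants: 23 (1R,3S,4R,5S)-3,4,5-tris[(tert-butyldimethylsilyl)oxy]-1-[2-(1,3-oxazol-5-ylmethyl)-1,3-oxazol-4-yl]hexyl 13-methyltetradecanoate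
Product: 24 (1R,3S,4R,5S)-3,4,5-trihydroxy-1-[2-(1,3-oxazol-5-ylmethyl)-1,3-oxazol-4-yl]hexyl 13-methyltetradecanoate
Conditions: HF·pyridine, pyridine, THF, 0 °C to rt
Reagents that add atoms: none
Why: Fluoride-mediated cleavage of the three silyl ethers in a buffered, slightly acidic medium, in which the C1 ester should neither shift to the freed C3 hydroxyl nor be cleaved; the oxazoles are stable to HF·pyridine.

## Compound list

1 | ethyl 2-(benzyloxy)acetate | CCOC(=O)COCc1ccccc1 | starting material
2 | ethyl 2-(benzyloxy)-3-oxobutanoate (racemic) | CCOC(=O)C(OCc1ccccc1)C(C)=O | intermediate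
3 | ethyl (2R,3S)-2-(benzyloxy)-3-hydroxybutanoate | CCOC(=O)[C@H](OCc1ccccc1)[C@H](C)O | intermediate
4 | ethyl (2R,3S)-2,3-dihydroxybutanoate | CCOC(=O)[C@H](O)[C@H](C)O | intermediate
5 | ethyl (2R,3S)-2,3-bis[(tert-butyldimethylsilyl)oxy]butanoate | CCOC(=O)[C@H](O[Si](C)(C)C(C)(C)C)[C@H](C)O[Si](C)(C)C(C)(C)C | intermediate
6 | (2R,3S)-2,3-bis[(tert-butyldimethylsilyl)oxy]butanal | O=C[C@H](O[Si](C)(C)C(C)(C)C)[C@H](C)O[Si](C)(C)C(C)(C)C | intermediate
7 | ethyl 3,3-diethoxypropanoate | CCOC(CC(=O)OCC)OCC | starting material
8 | L-serine methyl ester hydrochloride | Cl.COC(=O)[C@@H](N)CO | starting material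
9 | sodium 3,3-diethoxypropanoate | CCOC(CC(=O)[O-])OCC.[Na+] | intermediate
10 | methyl N-(3,3-diethoxypropanoyl)-L-serinate | COC(=O)[C@@H](NC(=O)CC(OCC)OCC)CO | intermediate
11 | methyl (4S)-2-(2,2-diethoxyethyl)-4,5-dihydro-1,3-oxazole-4-carboxylate | COC(=O)[C@@H]1COC(CC(OCC)OCC)=N1 | intermediate
12 | methyl 2-(2,2-diethoxyethyl)-1,3-oxazole-4-carboxylate | COC(=O)c1coc(CC(OCC)OCC)n1 | intermediate
13 | tosylmethyl isocyanide (TosMIC) | Cc1ccc(cc1)S(=O)(=O)C[N+]#[C-] | starting material
14 | methyl 2-(2-oxoethyl)-1,3-oxazole-4-carboxylate | COC(=O)c1coc(CC=O)n1 | intermediate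
15 | methyl 2-(1,3-oxazol-5-ylmethyl)-1,3-oxazole-4-carboxylate | COC(=O)c1coc(Cc2cnco2)n1 | intermediate
16 | N-methoxy-N-methyl-2-(1,3-oxazol-5-ylmethyl)-1,3-oxazole-4-carboxamide | CON(C)C(=O)c1coc(Cc2cnco2)n1 | intermediate
17 | 1-[2-(1,3-oxazol-5-ylmethyl)-1,3-oxazol-4-yl]ethan-1-one | CC(=O)c1coc(Cc2cnco2)n1 | intermediate
18 | 5-({4-[1-(trimethylsilyloxy)ethenyl]-1,3-oxazol-2-yl}methyl)-1,3-oxazole | C=C(O[Si](C)(C)C)c1coc(Cc2cnco2)n1 | intermediate
19 | (3S,4S,5S)-4,5-bis[(tert-butyldimethylsilyl)oxy]-3-hydroxy-1-[2-(1,3-oxazol-5-ylmethyl)-1,3-oxazol-4-yl]hexan-1-one (the C4 descriptor is S by CIP ranking only; the spatial arrangement is that of C4' in 24) | O=C(C[C@H](O)[C@H](O[Si](C)(C)C(C)(C)C)[C@H](C)O[Si](C)(C)C(C)(C)C)c1coc(Cc2cnco2)n1 | intermediate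
20 | (3S,4R,5S)-3,4,5-tris[(tert-butyldimethylsilyl)oxy]-1-[2-(1,3-oxazol-5-ylmethyl)-1,3-oxazol-4-yl]hexan-1-one | O=C(C[C@H](O[Si](C)(C)C(C)(C)C)[C@H](O[Si](C)(C)C(C)(C)C)[C@H](C)O[Si](C)(C)C(C)(C)C)c1coc(Cc2cnco2)n1 | intermediate
21 | (1R,3S,4R,5S)-3,4,5-tris[(tert-butyldimethylsilyl)oxy]-1-[2-(1,3-oxazol-5-ylmethyl)-1,3-oxazol-4-yl]hexan-1-ol | O[C@H](C[C@H](O[Si](C)(C)C(C)(C)C)[C@H](O[Si](C)(C)C(C)(C)C)[C@H](C)O[Si](C)(C)C(C)(C)C)c1coc(Cc2cnco2)n1 | intermediate
22 | 13-methyltetradecanoic acid | CC(C)CCCCCCCCCCCC(=O)O | starting material
23 | (1R,3S,4R,5S)-3,4,5-tris[(tert-butyldimethylsilyl)oxy]-1-[2-(1,3-oxazol-5-ylmethyl)-1,3-oxazol-4-yl]hexyl 13-methyltetradecanoate | CC(C)CCCCCCCCCCCC(=O)O[C@H](C[C@H](O[Si](C)(C)C(C)(C)C)[C@H](O[Si](C)(C)C(C)(C)C)[C@H](C)O[Si](C)(C)C(C)(C)C)c1coc(Cc2cnco2)n1 | intermediate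
24 | (1R,3S,4R,5S)-3,4,5-trihydroxy-1-[2-(1,3-oxazol-5-ylmethyl)-1,3-oxazol-4-yl]hexyl 13-methyltetradecanoate | CC(C)CCCCCCCCCCCC(=O)O[C@H](C[C@H](O)[C@H](O)[C@H](C)O)c1coc(Cc2cnco2)n1 | target

## Step count and weak points

Total: 16 steps. Longest linear sequence: 11 steps (steps 6 to 16, from 7 and 8); the polyol branch from 1 is 10 steps (steps 1 to 5 and 12 to 16).

**Step 2 (key step).** The most likely failure is weak discrimination between the two faces of a ketone flanked by a methyl group and an sp3 carbon, since the catalyst family is at its best with aryl ketones. Reduction could also outrun epimerisation at C2, letting the anti isomer build up. The fallback sets out from 1 and returns at 3, replacing catalyst control by auxiliary control and creating the diad in a C–C bond-forming step: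
- 1 is saponified (LiOH) to (benzyloxy)acetic acid F1.
- F1 is converted through its mixed pivalic anhydride into the imide of (R)-4-benzyl-1,3-oxazolidin-2-one, (4R)-4-benzyl-3-[(benzyloxy)acetyl]-1,3-oxazolidin-2-one F2.
- An Evans syn aldol addition (Bu2BOTf, Et3N, acetaldehyde) gives (4R)-4-benzyl-3-[(2R,3S)-2-(benzyloxy)-3-hydroxybutanoyl]-1,3-oxazolidin-2-one F3.
- Ethanolysis with EtOMgBr releases 3.

**Step 12.** Facial selectivity may erode if the Lewis acid is largely held by the oxazole nitrogens, which also lowers the nucleophilicity of 18, or the enol silane may be lost by protodesilylation before it adds. The fallback sets out from 17 and 6 and returns at 19, skipping 18. It is a reagent-controlled boron aldol through a closed transition state: 17 is enolised with Ipc2BCl and Et3N and added to 6 at −78 °C, followed by oxidative work-up. The enantiomer of Ipc2BCl is chosen to favour attack on the Si face of the aldehyde, the face that leads to 3S; both antipodes are at hand. This fallback makes no compound outside the list (F0).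

**Step 8.** Aldehyde 14 is enolisable toward the oxazole, and enolisation followed by self-condensation may outpace addition of the isocyanide anion. The fallback sets out from 13 and 8 and returns at 15; it builds the terminal ring first, from an aldehyde without an activated α-position:
- 13 is condensed (K2CO3, MeOH) with commercial 3-(benzyloxy)propanal to give 5-[2-(benzyloxy)ethyl]-1,3-oxazole F4.
- Hydrogenolysis (H2, Pd/C) gives 2-(1,3-oxazol-5-yl)ethan-1-ol F5.
- Oxidation (TEMPO, PhI(OAc)2, MeCN/H2O) gives (1,3-oxazol-5-yl)acetic acid F6.
- Coupling with 8 (EDC·HCl, HOBt, iPr2NEt) gives methyl N-[(1,3-oxazol-5-yl)acetyl]-L-serinate F7.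
- DAST and then BrCCl3/DBU close and dehydrogenate the central ring by way of methyl (4S)-2-(1,3-oxazol-5-ylmethyl)-4,5-dihydro-1,3-oxazole-4-carboxylate F8 to give 15.

**Step 14.** Catalyst control may be mismatched with the resident C3 centre, or borane may coordinate to the oxazole nitrogen next to the carbonyl and open an uncatalysed, unselective pathway. The fallback sets out from 20 and returns at 23, setting C1 by inversion instead of by hydride delivery. The enantiomeric (R)-catalyst, then the matched one, would give (1S,3S,4R,5S)-3,4,5-tris[(tert-butyldimethylsilyl)oxy]-1-[2-(1,3-oxazol-5-ylmethyl)-1,3-oxazol-4-yl]hexan-1-ol F9. Mitsunobu esterification of F9 with 22 (PPh3, diisopropyl azodicarboxylate) installs the acyl group with inversion and gives 23 directly, so step 15 is not needed.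

## Further compounds

F1 | step 2 | (benzyloxy)acetic acid | OC(=O)COCc1ccccc1
F2 | step 2 | (4R)-4-benzyl-3-[(benzyloxy)acetyl]-1,3-oxazolidin-2-one | O=C1OC[C@@H](Cc2ccccc2)N1C(=O)COCc3ccccc3
F3 | step 2 | (4R)-4-benzyl-3-[(2R,3S)-2-(benzyloxy)-3-hydroxybutanoyl]-1,3-oxazolidin-2-one | O=C1OC[C@@H](Cc2ccccc2)N1C(=O)[C@H](OCc3ccccc3)[C@H](C)O
F0 | step 12 | none | none
F4 | step 8 | 5-[2-(benzyloxy)ethyl]-1,3-oxazole | C(Cc1cnco1)OCc1ccccc1
F5 | step 8 | 2-(1,3-oxazol-5-yl)ethan-1-ol | OCCc1cnco1
F6 | step 8 | (1,3-oxazol-5-yl)acetic acid | OC(=O)Cc1cnco1
F7 | step 8 | methyl N-[(1,3-oxazol-5-yl)acetyl]-L-serinate | COC(=O)[C@@H](NC(=O)Cc1cnco1)CO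
F8 | step 8 | methyl (4S)-2-(1,3-oxazol-5-ylmethyl)-4,5-dihydro-1,3-oxazole-4-carboxylate | COC(=O)[C@@H]1COC(Cc2cnco2)=N1
F9 | step 14 | (1S,3S,4R,5S)-3,4,5-tris[(tert-butyldimethylsilyl)oxy]-1-[2-(1,3-oxazol-5-ylmethyl)-1,3-oxazol-4-yl]hexan-1-ol | O[C@@H](C[C@H](O[Si](C)(C)C(C)(C)C)[C@H](O[Si](C)(C)C(C)(C)C)[C@H](C)O[Si](C)(C)C(C)(C)C)c1coc(Cc2cnco2)n1
A1 | alternative 1 | 4-{(1R,3S)-1-[(4-methoxybenzyl)oxy]-3-[(tert-butyldimethylsilyl)oxy]-3-[(4R,5S)-2,2,5-trimethyl-1,3-dioxolan-4-yl]propyl}-2-(1,3-oxazol-5-ylmethyl)-1,3-oxazole | C(c1cnco1)c1nc(co1)[C@H](OCc1ccc(OC)cc1)C[C@H](O[Si](C)(C)C(C)(C)C)[C@@H]1OC(C)(C)O[C@H]1C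
A2 | alternative 1 | (4-{(1R,3S)-1-[(4-methoxybenzyl)oxy]-3-[(tert-butyldimethylsilyl)oxy]-3-[(4R,5S)-2,2,5-trimethyl-1,3-dioxolan-4-yl]propyl}-1,3-oxazol-2-yl)acetaldehyde | O=CCc1nc(co1)[C@H](OCc1ccc(OC)cc1)C[C@H](O[Si](C)(C)C(C)(C)C)[C@@H]1OC(C)(C)O[C@H]1C
A3 | alternative 2 | 1-C-[2-(1,3-oxazol-5-ylmethyl)-1,3-oxazol-4-yl]-3,4-O-isopropylidene-L-fucal | C[C@@H]1OC(=C[C@@H]2OC(C)(C)O[C@H]12)c1coc(Cc2cnco2)n1
A4 | alternative 2 | tributyl(3,4-O-isopropylidene-L-fucal-1-yl)stannane | C[C@@H]1OC(=C[C@@H]2OC(C)(C)O[C@H]12)[Sn](CCCC)(CCCC)CCCC
A5 | alternative 2 | 2-(1,3-oxazol-5-ylmethyl)-1,3-oxazol-4-yl trifluoromethanesulfonate | O=S(=O)(Oc1coc(Cc2cnco2)n1)C(F)(F)F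
A6 | alternative 3 | (1R,3S)-3-[(tert-butyldimethylsilyl)oxy]-1-[2-(1,3-oxazol-5-ylmethyl)-1,3-oxazol-4-yl]-3-[(4R,5S)-2,2,5-trimethyl-1,3-dioxolan-4-yl]propyl 13-methyltetradecanoate | CC(C)CCCCCCCCCCCC(=O)O[C@H](C[C@H](O[Si](C)(C)C(C)(C)C)[C@@H]1OC(C)(C)O[C@H]1C)c1coc(Cc2cnco2)n1
A7 | alternative 3 | chloro(4-{(1R,3S)-1-[(13-methyltetradecanoyl)oxy]-3-[(tert-butyldimethylsilyl)oxy]-3-[(4R,5S)-2,2,5-trimethyl-1,3-dioxolan-4-yl]propyl}-1,3-oxazol-2-yl)zinc | CC(C)CCCCCCCCCCCC(=O)O[C@H](C[C@H](O[Si](C)(C)C(C)(C)C)[C@@H]1OC(C)(C)O[C@H]1C)c1coc([Zn]Cl)n1
A8 | alternative 3 | 5-(bromomethyl)-1,3-oxazole | BrCc1cnco1
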